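We begin with an easy division: oak and ash both carry 6.1 mol% of initiator on free monomer, so the free monomer charged per initiator is 16.4, and we call this the share per initiator. If each initiator begins one chain, the average asked for, the number-average degree of polymerisation, is this share times the fraction of the charge in chains. That condition is a guess, since the runs do not show chains.

common to all: initiator 6.1 mol%
- red: free monomer 0.11 M; run made earlier
- amber: free monomer 0.15 M; run made earlier
- oak: free monomer 0.20 M; time 3.0 d
- ash: free monomer 0.10 M; time 3.0 d

| red: time / h | red: monomer in chains / % | amber: time / h | amber: monomer in chains / % |
|---|---|---|---|
| 3.00 | 64.1 | 3.00 | 72.2 |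
| 5.00 | 77.4 | 5.00 | 84.0 |
| 10.0 | 89.4 | 10.0 | 92.1 |
| 20.0 | 95.0 | 20.0 | 95.9 |
| 40.0 | 98.1 | 40.0 | 100.2 |

(readings scatter by 1 percentage point)

- the average divides the monomer in chains by the number of chains begun, living and dead together
- the numbers in the tables scatter by 1 percentage point (one standard deviation)
- the earlier runs do not show the number of chains; that part of a forecast is a guess

1. which of the two ends with the longer chains by the average number of monomer units in a chain (chains begun, living or dead) ("neither" if they lie within 10%) (oak / ash / neither)
2. average number of monomer units in a chain (chains begun, living or dead) at the end, oak
3. average number of monomer units in a chain (chains begun, living or dead) at the end, ash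

The readings supply that fraction if we compare runs by charge times time. Amber's first reading, on a clock 1.36 times red's first, lies between red's first two. On the first rung the bulk goes: at 3.00 h red reads 36 percentage points of the charge outside chains. Then comes a slow tail. Between 10.0 h and 20.0 h that remainder falls to half, and at 40.0 h it reads 1.9 points, with a scatter of 1 point. The last rung lies beyond the readings: at the asked time oak's clock is 3.27 times red's last, and ash's is 1.64 times.

Our first round takes the fraction as one and gives the share for both flasks. For the second round we put the tail back, letting the remainder shrink inversely with the clock. On this estimate of ours, oak keeps a fraction 0.00581 outside chains and reaches 16.3, while ash keeps 0.0116 and reaches 16.2. These lie within 10%.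

The forecast says neither, with 16.3 for oak and 16.2 for ash: “Dead chains still count, so the average is conversion divided by the initiator fraction”.

The simulation gives neither, with 16.3 for oak and 16.1 for ash.

    free monomer + initiator → living end + monomer in chains (k = 16.0 /M/h)
    free monomer + living end → monomer in chains + living end, rate k2*[living end]*[free monomer] (k = 77.0 /M/h)
    free monomer → uncatalysed product (k = 0.00270 /h)
    initiator → spent initiator A (k = 1.50 × 10⁻⁴ /h)
    2 living end → dead end B (k = 26.0 /M/h)

In ash at 3.00 d, 98.1% of the free monomer charged is in chains, 1.31% is uncatalysed product and 0.573% is free monomer, and the share per initiator times the part in chains is 16.1. A neighbour of ash charged with 10 mol% of initiator has a share of 10.0, and with 99.0% of its free monomer in chains and 0.75% of its initiator still there at 3.00 d, it stands at 9.98.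

The earlier runs and the new flask are calculated with made-up constants; the scatter is artificial.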